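**Retrosynthetic overview**

1. Ring numbering used throughout: C1(Me)(Cl)–C2H2–C3(Me)(C7H=C8HBr)–C4HBr–C5H2–C6HCl. The plan rests on C1, the ring carbon that carries methyl and chlorine and lies between C2 and C6: it is inserted as a CH3–C unit into the C6–C2 bond of a cyclopentanone whose C3/C4 pair is set beforehand.
2. Target 24 ⇒ aldehyde 22 (Takai bromo-olefination makes C7=C8) ⇒ vinyl compound 20 ⇒ C4 alcohol 17 (invertive bromination) ⇒ C6 alcohol 14 (invertive chlorination) ⇒ ketone 13 (face-selective reduction).
3. Key disconnection: 2-chloro-2-methylcyclohexanone 13 ⇒ 1-(1,1-dibromoethyl)cyclopentanol 9, by bromine–lithium exchange, 1,2-shift of C2 from C6 to C1, and chlorination of the resulting C6=C1 enolate at C1.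
4. Carbinol 9 ⇒ cyclopentanone 7 + 1,1-dibromoethane; 7 ⇒ enone 4 (vinyl-copper addition anti to the C4 silyloxy group) ⇒ purchased (R)-4-silyloxycyclopentenone 1 (methyl addition, then dehydrogenation).
5. Ring order: the five-membered ring is bought; the cyclohexane is the only ring formed, by enlargement in step 5.

Key step: step 5

Assumption: the target is taken as drawn, with C1–Cl, C6–Cl, C4–Br and the bromovinyl group on one ring face and both methyl groups on the other; (R)-4-(tert-butyldimethylsilyloxy)cyclopent-2-en-1-one is treated as a purchasable enantiopure building block, and positions are quoted in the target numbering also for the five-membered precursors (C6 = carbonyl carbon, C1 not yet present).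

**Route**

Step 1
Reactants: 1 (R)-4-(tert-butyldimethylsilyloxy)cyclopent-2-en-1-one; 2 methylmagnesium bromide
Product: 3 tert-butyldimethyl{[(1R,2R)-2-methyl-4-(trimethylsilyloxy)cyclopent-3-en-1-yl]oxy}silane (methyl trans to OTBS)
Conditions: MeMgBr, CuBr·SMe2 (10 mol %), TMSCl, THF, −78 °C; Et3N, cold aq. NaHCO3
Reagents that add atoms: methylmagnesium bromide, C[Mg]Br; chlorotrimethylsilane, C[Si](C)(C)Cl
Why: Copper-catalysed, TMSCl-accelerated conjugate addition of the Grignard reagent should deliver methyl to C3 anti to the C4 silyloxy group and trap the enolate regiospecifically as the C6=C2 silyl enol ether, which keeps the β-silyloxy group from elimination; the C3 configuration is immaterial because C3 becomes trigonal again in step 2.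

Step 2
Reactants: 3 tert-butyldimethyl{[(1R,2R)-2-methyl-4-(trimethylsilyloxy)cyclopent-3-en-1-yl]oxy}silane
Product: 4 (R)-4-(tert-butyldimethylsilyloxy)-3-methylcyclopent-2-en-1-one
Conditions: Pd(OAc)2 (10 mol %), O2 (1 atm), DMSO, 25 °C
Reagents that add atoms: none
Why: Saegusa–Ito oxidation, in which palladation of the silyl enol ether at C2 and syn β-hydride elimination of the C3 hydrogen should return the enone with the methyl group now on C3, the C4 stereocentre not being touched.

Step 3
Reactants: 4 (R)-4-(tert-butyldimethylsilyloxy)-3-methylcyclopent-2-en-1-one; 5 vinylmagnesium bromide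
Product: 7 (3S,4R)-4-(tert-butyldimethylsilyloxy)-3-ethenyl-3-methylcyclopentan-1-one, via trimethylsilyl enol ether 6 (not isolated)
Conditions: CH2=CHMgBr, CuBr·SMe2 (20 mol %), TMSCl, HMPA, THF, −78 to −40 °C; then 1 M aq. HCl, THF, 0 °C
Reagents that add atoms: vinylmagnesium bromide, C=C[Mg]Br
Why: Copper-catalysed conjugate addition to the β,β-disubstituted enone, driven by TMSCl/HMPA, should bring the vinyl group to C3 on the face opposite the adjacent C4 silyloxy group, which sets the quaternary centre with vinyl trans to OTBS, and brief acid hydrolysis of enol ether 6 gives the ketone without β-elimination.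

Step 4
Reactants: 7 (3S,4R)-4-(tert-butyldimethylsilyloxy)-3-ethenyl-3-methylcyclopentan-1-one; 8 1,1-dibromoethane
Product: 9 (1R,3S,4R)-4-(tert-butyldimethylsilyloxy)-1-(1,1-dibromoethyl)-3-ethenyl-3-methylcyclopentan-1-ol
Conditions: CH3CHBr2, LiN(i-Pr)2, THF–Et2O, −100 °C; then 7, −100 to −78 °C; AcOH, −78 °C
Reagents that add atoms: 1,1-dibromoethane, CC(Br)Br
Why: 1,2-Addition of the preformed lithium carbenoid 1,1-dibromoethyllithium (strongly nucleophilic and weakly basic at this temperature) to the ketone should give the tertiary carbinol, attack being expected anti to the C4 silyloxy and C3 methyl groups; the carbinol configuration is of no consequence because this carbon becomes the C6 carbonyl in step 5, so either epimer is carried on.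

Step 5
Reactants: 9 (1R,3S,4R)-4-(tert-butyldimethylsilyloxy)-1-(1,1-dibromoethyl)-3-ethenyl-3-methylcyclopentan-1-ol; 10 N-chlorosuccinimide
Product: 13 (2S,4S,5R)-5-(tert-butyldimethylsilyloxy)-2-chloro-4-ethenyl-2,4-dimethylcyclohexan-1-one, via lithium alkoxide carbenoid 11 (not isolated), via lithium enolate 12 (not isolated)
Conditions: n-BuLi (2.1 equiv), THF, −95 °C, then −78 to −20 °C; NCS, THF, −78 °C; AcOH
Reagents that add atoms: N-chlorosuccinimide, O=C1CCC(=O)N1Cl
Why: Two equivalents of n-BuLi give first the lithium alkoxide and then, by bromine–lithium exchange, the α-bromo-α-lithio carbenoid 11; on warming, the alkoxide pushes the C6–C2 ring bond onto the carbenoid carbon C1 as bromide leaves, so that the C1–C2 bond and the lithium enolate 12 (C6=C1) form in one event, and NCS then transfers chlorine to C1. The closest known reaction type is the β-oxido carbenoid ring enlargement of dihaloalkyllithium–cycloalkanone adducts, followed by electrophilic α-chlorination of a lithium enolate. The cyclohexane ring is not closed by cyclisation but arises by one-carbon enlargement of the cyclopentane through this 1,2-alkyl shift, which also erases the carbinol centre so that both epimers of 9 converge. The new stereocentre C1 is set by the face on which NCS attacks 12: with the C4 silyloxy group pseudoaxial (avoiding the two gauche contacts at the quaternary C3), the vinyl group is axial and the C3 methyl equatorial, so stereoelectronically favoured axial attack at C1 should occur on the vinyl face, past a flat sp2 group and not a syn-axial methyl, placing chlorine cis to vinyl. The step needs migration of C2 and not C5, which should be secured by the inductively withdrawing, silyloxy-bearing C4 next to C5 (lower migratory aptitude) against the electron-rich quaternary C3 next to C2; chlorination only at C1 is inherent, because the enolate is generated regiospecifically and C5 is never deprotonated, so the β-silyloxy group cannot be eliminated.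

Step 6
Reactants: 13 (2S,4S,5R)-5-(tert-butyldimethylsilyloxy)-2-chloro-4-ethenyl-2,4-dimethylcyclohexan-1-one
Product: 14 (1S,2S,4S,5R)-5-(tert-butyldimethylsilyloxy)-2-chloro-4-ethenyl-2,4-dimethylcyclohexan-1-ol (C6–OH trans to C1–Cl)
Conditions: LiBH(s-Bu)3, THF, −78 °C; AcOH, −78 °C
Reagents that add atoms: none
Why: Bulky-hydride ketone reduction: in the favoured chair of 13 (C1–Cl and C3-vinyl axial on one face, both methyl groups equatorial, C4–OSi axial on the other face) the axial path to C6 is blocked by the syn-axial silyloxy group, so hydride should enter equatorially from the chlorine-bearing face and give the axial C6 alcohol trans to the C1 chlorine, and the cold acidic quench prevents closure of this trans-chlorohydrin to an epoxide.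

Step 7
Reactants: 14 (1S,2S,4S,5R)-5-(tert-butyldimethylsilyloxy)-2-chloro-4-ethenyl-2,4-dimethylcyclohexan-1-ol; 10 N-chlorosuccinimide
Product: 16 tert-butyl{[(1R,2S,4S,5R)-4,5-dichloro-2-ethenyl-2,4-dimethylcyclohexyl]oxy}dimethylsilane (C1–Cl and C6–Cl cis), via alkoxyphosphonium chloride 15 (not isolated)
Conditions: PPh3, NCS, THF, 0 °C; then 14, 0 to 45 °C
Reagents that add atoms: N-chlorosuccinimide, O=C1CCC(=O)N1Cl
Why: Appel-type deoxychlorination: the alcohol is activated as alkoxyphosphonium chloride 15 and displaced by chloride in an SN2 reaction with inversion at C6, which places the new chlorine cis to the C1 chlorine; the non-ionising medium should disfavour bridging by the neighbouring chlorine, and this reagent pair is known to invert secondary carbinols flanked by fully substituted carbons.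

Step 8
Reactants: 16 tert-butyl{[(1R,2S,4S,5R)-4,5-dichloro-2-ethenyl-2,4-dimethylcyclohexyl]oxy}dimethylsilane
Product: 17 (1R,2S,4S,5R)-4,5-dichloro-2-ethenyl-2,4-dimethylcyclohexan-1-ol
Conditions: HF·pyridine, pyridine, THF, 0 to 25 °C
Reagents that add atoms: none
Why: Acidic fluoride cleavage of the silyl ether should free the C4 alcohol without touching the tertiary and secondary chlorides, which a basic fluoride source could dehydrochlorinate; no stereocentre is affected.

Step 9
Reactants: 17 (1R,2S,4S,5R)-4,5-dichloro-2-ethenyl-2,4-dimethylcyclohexan-1-ol; 18 N-bromosuccinimide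
Product: 20 (1S,2S,4S,5R)-1-bromo-4,5-dichloro-2-ethenyl-2,4-dimethylcyclohexane, via alkoxyphosphonium bromide 19 (not isolated)
Conditions: PPh3, NBS, CH2Cl2, −20 °C; then 17, −20 to 25 °C
Reagents that add atoms: N-bromosuccinimide, O=C1CCC(=O)N1Br
Why: Appel-type deoxybromination: bromide displaces the alkoxyphosphonium group of 19 in an SN2 reaction with inversion at C4, putting bromine cis to the C3 vinyl group; the carbinol is neopentylic, but triphenylphosphine/N-halosuccinimide reagents are known to invert secondary alcohols next to a methyl- and vinyl-bearing quaternary carbon.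

Step 10
Reactants: 20 (1S,2S,4S,5R)-1-bromo-4,5-dichloro-2-ethenyl-2,4-dimethylcyclohexane
Product: 22 (1S,2S,4R,5S)-2-bromo-4,5-dichloro-1,5-dimethylcyclohexane-1-carbaldehyde, via secondary ozonide 21 (not isolated)
Conditions: O3, CH2Cl2, −78 °C; then PPh3, −78 to 25 °C
Reagents that add atoms: ozone, [O-][O+]=O
Why: Ozonolysis of the only alkene with reductive work-up should give the C7 aldehyde, which has no α-hydrogen (C3 is quaternary), so neither epimerisation nor β-elimination of the C4 bromide is possible.

Step 11
Reactants: 22 (1S,2S,4R,5S)-2-bromo-4,5-dichloro-1,5-dimethylcyclohexane-1-carbaldehyde; 23 bromoform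
Product: 24 (1S,2S,4S,5R)-1-bromo-2-[(E)-2-bromoethenyl]-4,5-dichloro-2,4-dimethylcyclohexane (target)
Conditions: CHBr3, CrBr2, THF, 0 to 25 °C
Reagents that add atoms: bromoform, BrC(Br)Br
Why: Takai olefination: the geminal dichromium reagent formed from bromoform and divalent chromium adds to the aldehyde and eliminates to the (E)-alkenyl bromide, the E geometry following from the anti arrangement of the bulky ring and bromine in the elimination; CrBr2 in place of CrCl2 excludes halide scrambling to an alkenyl chloride, and the alkyl halides should be inert to divalent chromium in THF at this temperature.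

**Compound list**

1 | (R)-4-(tert-butyldimethylsilyloxy)cyclopent-2-en-1-one | O=C1C=C[C@H](O[Si](C)(C)C(C)(C)C)C1 | starting material
2 | methylmagnesium bromide | C[Mg]Br | starting material
3 | tert-butyldimethyl{[(1R,2R)-2-methyl-4-(trimethylsilyloxy)cyclopent-3-en-1-yl]oxy}silane | C[Si](C)(C)OC1=C[C@@H](C)[C@H](O[Si](C)(C)C(C)(C)C)C1 | intermediate
4 | (R)-4-(tert-butyldimethylsilyloxy)-3-methylcyclopent-2-en-1-one | CC1=CC(=O)C[C@H]1O[Si](C)(C)C(C)(C)C | intermediate
5 | vinylmagnesium bromide | C=C[Mg]Br | starting material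
6 | tert-butyl{[(1R,2R)-2-ethenyl-2-methyl-4-(trimethylsilyloxy)cyclopent-3-en-1-yl]oxy}dimethylsilane (not isolated) | C[Si](C)(C)OC1=C[C@@](C)(C=C)[C@H](O[Si](C)(C)C(C)(C)C)C1 | intermediate
7 | (3S,4R)-4-(tert-butyldimethylsilyloxy)-3-ethenyl-3-methylcyclopentan-1-one (vinyl trans to OTBS) | O=C1C[C@@](C)(C=C)[C@H](O[Si](C)(C)C(C)(C)C)C1 | intermediate
8 | 1,1-dibromoethane | CC(Br)Br | starting material
9 | (1R,3S,4R)-4-(tert-butyldimethylsilyloxy)-1-(1,1-dibromoethyl)-3-ethenyl-3-methylcyclopentan-1-ol (expected carbinol epimer; the other converges) | CC(Br)(Br)[C@@]1(O)C[C@@](C)(C=C)[C@H](O[Si](C)(C)C(C)(C)C)C1 | intermediate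
10 | N-chlorosuccinimide | O=C1CCC(=O)N1Cl | starting material
11 | lithium alkoxide of 9 carrying a 1-bromo-1-lithioethyl group (carbenoid, not isolated; carbenoid carbon not configurationally defined) | CC([Li])(Br)[C@@]1(O[Li])C[C@@](C)(C=C)[C@H](O[Si](C)(C)C(C)(C)C)C1 | intermediate
12 | lithium (4S,5R)-5-(tert-butyldimethylsilyloxy)-4-ethenyl-2,4-dimethylcyclohex-1-en-1-olate (not isolated) | [Li]OC1=C(C)C[C@@](C)(C=C)[C@H](O[Si](C)(C)C(C)(C)C)C1 | intermediate
13 | (2S,4S,5R)-5-(tert-butyldimethylsilyloxy)-2-chloro-4-ethenyl-2,4-dimethylcyclohexan-1-one | C[C@]1(Cl)C[C@@](C)(C=C)[C@H](O[Si](C)(C)C(C)(C)C)CC1=O | intermediate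
14 | (1S,2S,4S,5R)-5-(tert-butyldimethylsilyloxy)-2-chloro-4-ethenyl-2,4-dimethylcyclohexan-1-ol | C[C@]1(Cl)C[C@@](C)(C=C)[C@H](O[Si](C)(C)C(C)(C)C)C[C@@H]1O | intermediate
15 | {[(1S,2S,4S,5R)-5-(tert-butyldimethylsilyloxy)-2-chloro-4-ethenyl-2,4-dimethylcyclohexyl]oxy}triphenylphosphonium chloride (not isolated) | C[C@]1(Cl)C[C@@](C)(C=C)[C@H](O[Si](C)(C)C(C)(C)C)C[C@@H]1O[P+](c1ccccc1)(c1ccccc1)c1ccccc1.[Cl-] | intermediate
16 | tert-butyl{[(1R,2S,4S,5R)-4,5-dichloro-2-ethenyl-2,4-dimethylcyclohexyl]oxy}dimethylsilane | C[C@]1(Cl)C[C@@](C)(C=C)[C@H](O[Si](C)(C)C(C)(C)C)C[C@H]1Cl | intermediate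
17 | (1R,2S,4S,5R)-4,5-dichloro-2-ethenyl-2,4-dimethylcyclohexan-1-ol | C[C@]1(Cl)C[C@@](C)(C=C)[C@H](O)C[C@H]1Cl | intermediate
18 | N-bromosuccinimide | O=C1CCC(=O)N1Br | starting material
19 | {[(1R,2S,4S,5R)-4,5-dichloro-2-ethenyl-2,4-dimethylcyclohexyl]oxy}triphenylphosphonium bromide (not isolated) | C[C@]1(Cl)C[C@@](C)(C=C)[C@H](O[P+](c2ccccc2)(c2ccccc2)c2ccccc2)C[C@H]1Cl.[Br-] | intermediate
20 | (1S,2S,4S,5R)-1-bromo-4,5-dichloro-2-ethenyl-2,4-dimethylcyclohexane | C[C@]1(Cl)C[C@@](C)(C=C)[C@@H](Br)C[C@H]1Cl | intermediate
21 | 3-[(1S,2S,4R,5S)-2-bromo-4,5-dichloro-1,5-dimethylcyclohexyl]-1,2,4-trioxolane (secondary ozonide, not isolated; trioxolane carbon undefined) | C[C@]1(Cl)C[C@@](C)(C2OCOO2)[C@@H](Br)C[C@H]1Cl | intermediate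
22 | (1S,2S,4R,5S)-2-bromo-4,5-dichloro-1,5-dimethylcyclohexane-1-carbaldehyde | C[C@]1(Cl)C[C@@](C)(C=O)[C@@H](Br)C[C@H]1Cl | intermediate
23 | bromoform | BrC(Br)Br | starting material
24 | (1S,2S,4S,5R)-1-bromo-2-[(E)-2-bromoethenyl]-4,5-dichloro-2,4-dimethylcyclohexane | C[C@]1(Cl)C[C@@](C)(/C=C/Br)[C@@H](Br)C[C@H]1Cl | target

**Step count and risk**

Total step count: 11. Longest linear sequence: 11 steps (1 to 24).

Steps most likely to fail:

Step 5. The carbenoid rearrangement may move the wrong ring carbon (C5 in place of C2), or the carbenoid may decay by a 1,2-hydride shift before it rearranges. The chlorination of enolate 12 may also discriminate poorly between the two faces; C1 epimers would be separated at 13. The fallback places the new carbon between C6 and C2 by construction. It sets out from silyl enol ether 6, isolated by non-aqueous work-up of step 3. Dibromocarbene addition (CHBr3, KOt-Bu, pentane, −30 °C) gives the dibromocyclopropane F1. On warming in toluene this opens, with loss of the silyl group and one bromine, to the ring-enlarged 2-bromocyclohexenone F2. Stille methylation (Me4Sn, PdCl2(PPh3)2, CuI, DMF, 60 °C) gives the 2-methylcyclohexenone F3. Conjugate reduction with [(Ph3P)CuH]6 in the presence of TMSCl (THF, −40 to 0 °C) gives the trimethylsilyl enol ether F4, the silyl counterpart of 12. NCS in THF at 0 °C then chlorinates C1, and the sequence comes back to the route at 13.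

Step 7. Activation and displacement at C6, which is flanked by the tertiary C1 chloride, may be slow. Bridging by the neighbouring chlorine (retention), elimination toward C5 or closure to the C1–C6 epoxide could then take over. The fallback replaces the bulky phosphonium leaving group by a sulfonate that reacts at low temperature. It sets out from 14: Tf2O, pyridine, CH2Cl2, −40 °C should give the C6 trifluoromethanesulfonate F5. Bu4NCl in toluene at −20 to 0 °C should displace it with inversion and return to the route at 16.

Step 9. At the neopentylic C4 carbinol, ionisation with participation or 1,2-shift of the neighbouring vinyl group, or elimination toward C5, may outrun direct displacement. The fallback postpones the displacement until the vinyl group has become the much less π-donating bromoalkene. It sets out from 16: ozonolysis (O3, CH2Cl2, −78 °C; then PPh3) via the secondary ozonide F6 gives the silyloxy aldehyde F7. Takai olefination (CHBr3, CrBr2, THF) gives the (E)-bromoalkene silyl ether F8. HF·pyridine gives the bromoalkene alcohol F9. PPh3/NBS, via the alkoxyphosphonium bromide F10, then brominates C4 with inversion and arrives directly at 24.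

**Further compounds**

F1 | step 5 | 6,6-dibromobicyclo[3.1.0]hexane adduct of 6 (cyclopropane across C6–C2, bridgehead OSiMe3; ring-fusion face not controlled; C3 and C4 as in 6) | C[Si](C)(C)OC12C(Br)(Br)C1[C@@](C)(C=C)[C@H](O[Si](C)(C)C(C)(C)C)C2
F2 | step 5 | 2-bromo-5-(tert-butyldimethylsilyloxy)-4-ethenyl-4-methylcyclohex-2-en-1-one (C3 and C4 as in 7) | O=C1C(Br)=C[C@@](C)(C=C)[C@H](O[Si](C)(C)C(C)(C)C)C1
F3 | step 5 | 5-(tert-butyldimethylsilyloxy)-4-ethenyl-2,4-dimethylcyclohex-2-en-1-one (C3 and C4 as in 7) | CC1=C[C@@](C)(C=C)[C@H](O[Si](C)(C)C(C)(C)C)CC1=O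
F4 | step 5 | trimethylsilyl enol ether corresponding to enolate 12 | C[Si](C)(C)OC1=C(C)C[C@@](C)(C=C)[C@H](O[Si](C)(C)C(C)(C)C)C1
F5 | step 7 | C6 trifluoromethanesulfonate of 14 | C[C@]1(Cl)C[C@@](C)(C=C)[C@H](O[Si](C)(C)C(C)(C)C)C[C@@H]1OS(=O)(=O)C(F)(F)F
F6 | step 9 | secondary ozonide of 16 (trioxolane carbon undefined) | C[C@]1(Cl)C[C@@](C)(C2OCOO2)[C@H](O[Si](C)(C)C(C)(C)C)C[C@H]1Cl
F7 | step 9 | 2-(tert-butyldimethylsilyloxy)-4,5-dichloro-1,4-dimethylcyclohexane-1-carbaldehyde (configuration as in 16) | C[C@]1(Cl)C[C@@](C)(C=O)[C@H](O[Si](C)(C)C(C)(C)C)C[C@H]1Cl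
F8 | step 9 | tert-butyldimethylsilyl ether of the C4 alcohol bearing the (E)-2-bromoethenyl group at C3 (configuration as in 16) | C[C@]1(Cl)C[C@@](C)(/C=C/Br)[C@H](O[Si](C)(C)C(C)(C)C)C[C@H]1Cl
F9 | step 9 | 2-[(E)-2-bromoethenyl]-4,5-dichloro-2,4-dimethylcyclohexan-1-ol (configuration as in 17) | C[C@]1(Cl)C[C@@](C)(/C=C/Br)[C@H](O)C[C@H]1Cl
F10 | step 9 | alkoxytriphenylphosphonium bromide of F9 | C[C@]1(Cl)C[C@@](C)(/C=C/Br)[C@H](O[P+](c2ccccc2)(c2ccccc2)c2ccccc2)C[C@H]1Cl.[Br-]
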